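**Retrosynthetic overview**
1. Caespitol 15 ⇐ desilylation of 14 ⇐ thermal diaxial→diequatorial Br/Cl interchange of 13 ⇐ tertiary alcohol→bromide ⇐ trans-diaxial chlorohydrin 12 ⇐ cyclohexene 11.
2. 11 ⇐ one-flask cascade from acyclic enone 7, isoprene 8, a Br+ source and AlMe3: the ketone oxygen opens the bromonium ion (oxane closes, C–Br set), the resulting 2-vinyl oxocarbenium ion undergoes an ionic Diels–Alder reaction (cyclohexene closes), and AlMe3 methylates the cation (quaternary ether carbon).
3. 7 ⇐ vinyl Grignard acylation of a Weinreb amide ⇐ methyl (R)-glycidate 1 + isobutenyl Grignard 2.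
4. Ring order: oxane first, cyclohexene second, both in step 4. The glycidate carbinol centre controls the three new centres of the core; the two halogen-bearing ring carbons are set in steps 5–7.

Assumption: enantiopure methyl (R)-glycidate is accepted as a commercial chiral-pool starting material.

Oxane numbering used below: O1, C2 (quaternary, bears the ring), C3 (O-substituted), C5 (Br), C6 (CMe2).

**Step 1**
Reactants: 1 methyl (2R)-oxirane-2-carboxylate (methyl (R)-glycidate); 2 (2-methylprop-1-en-1-yl)magnesium bromide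
Product: 3 methyl (2R)-2-hydroxy-5-methylhex-4-enoate
Conditions: CuI (10 mol %), THF, −78 → −40 °C; aq. NH4Cl
Reagents that add atoms: none
Why: Copper-catalysed SN2 opening of the terminal epoxide by the alkenyl Grignard reagent (organocuprate epoxide opening) occurs at the CH2 carbon, so the stereocentre of 1 is untouched and stays R; it becomes C3 of the oxane.

**Step 2**
Reactants: 3 methyl (2R)-2-hydroxy-5-methylhex-4-enoate
Product: 4 methyl (2R)-2-[(tert-butyldimethylsilyl)oxy]-5-methylhex-4-enoate
Conditions: TBSCl, imidazole, DMF, rt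
Reagents that add atoms: tert-butyldimethylsilyl chloride, CC(C)(C)[Si](C)(C)Cl
Why: Standard silylation of a secondary alcohol (Corey TBS protection); the bulky silyl ether later suppresses O-participation and steers the cascade, and no stereocentre is affected.

**Step 3**
Reactants: 4 methyl (2R)-2-[(tert-butyldimethylsilyl)oxy]-5-methylhex-4-enoate; 5 vinylmagnesium bromide
Product: 7 (4R)-4-[(tert-butyldimethylsilyl)oxy]-7-methylocta-1,6-dien-3-one, via Weinreb amide 6 (not isolated)
Conditions: MeNH(OMe)·HCl (1.5 equiv), i-PrMgCl (3.0 equiv), THF, −20 °C; then 5 (2.5 equiv), −20 → 0 °C; inverse quench into cold 1 M HCl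
Reagents that add atoms: none
Why: Aminolysis of the ester by the magnesium amide gives Weinreb amide 6, whose chelated tetrahedral adduct with 5 stops at the ketone (Weinreb ketone synthesis); the α-silyloxy centre is not enolised at −20 °C.

**Step 4**
Reactants: 7 (4R)-4-[(tert-butyldimethylsilyl)oxy]-7-methylocta-1,6-dien-3-one; 8 isoprene
Product: 11 tert-butyl{[(2R,3R,5R)-5-bromo-2,6,6-trimethyl-2-[(1S)-4-methylcyclohex-3-en-1-yl]oxan-3-yl]oxy}dimethylsilane, via vinyl oxocarbenium triflate 9 (not isolated), via cyclohexenyl oxocarbenium triflate 10 (not isolated)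
Conditions: NBS (1.0 equiv), TMSOTf (1.1 equiv), CH2Cl2, −78 → −40 °C; then 8 (5 equiv), −78 °C; then AlMe3 (3 equiv), −78 → −40 °C; aqueous potassium sodium tartrate
Reagents that add atoms: N-bromosuccinimide, O=C1CCC(=O)N1Br; trimethylaluminium, C[Al](C)C
Why: Proposed new method: TMSOTf-activated NBS forms the bromonium ion of the prenyl alkene, which the enone oxygen opens at the tertiary carbon (6-endo, anti; closest known types: bromolactonisation and bromoketalisation of prenyl carbonyl compounds) to give the 2-vinyl oxocarbenium ion 9, a cationic dienophile that adds isoprene para-selectively (closest known type: Gassman ionic Diels–Alder reaction of vinyl oxocarbenium ions) to give 10, which AlMe3 methylates along the axial trajectory (closest known type: AlMe3 C-methylation of ketal-derived cyclic oxocarbenium ions); the C3 silyloxy group stays pseudoaxial to avoid A1,2 strain with the C2 substituent, so bromine ends equatorial and trans to it (C5 R), the diene adds to the s-cis vinyl group on the face anti to it (ring carbon S), and methyl enters anti to it (C2 R).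

**Step 5**
Reactants: 11 tert-butyl{[(2R,3R,5R)-5-bromo-2,6,6-trimethyl-2-[(1S)-4-methylcyclohex-3-en-1-yl]oxan-3-yl]oxy}dimethylsilane
Product: 12 (1R,2R,4S)-4-[(2R,3R,5R)-5-bromo-3-[(tert-butyldimethylsilyl)oxy]-2,6,6-trimethyloxan-2-yl]-2-chloro-1-methylcyclohexan-1-ol
Conditions: trichloroisocyanuric acid (0.40 equiv), acetone/H2O 4:1, 0 °C → rt
Reagents that add atoms: trichloroisocyanuric acid, O=C1N(Cl)C(=O)N(Cl)C(=O)N1Cl; water, O
Why: Chlorohydroxylation (cohalogenation): Cl+ adds to the less substituted alkene carbon by axial attack on the half-chair that keeps the oxanyl group equatorial, and water opens the chloronium ion at the tertiary carbon from the opposite face, giving the Markovnikov trans-diaxial chlorohydrin (Cl trans and OH cis to the oxanyl group), as in the halohydrin chemistry of limonene.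

**Step 6**
Reactants: 12 (1R,2R,4S)-4-[(2R,3R,5R)-5-bromo-3-[(tert-butyldimethylsilyl)oxy]-2,6,6-trimethyloxan-2-yl]-2-chloro-1-methylcyclohexan-1-ol
Product: 13 tert-butyl{[(2R,3R,5R)-5-bromo-2-[(1S,3R,4R)-4-bromo-3-chloro-4-methylcyclohexyl]-2,6,6-trimethyloxan-3-yl]oxy}dimethylsilane
Conditions: TMSBr (2.5 equiv), CH2Cl2, −20 → 0 °C
Reagents that add atoms: bromotrimethylsilane, C[Si](C)(C)Br
Why: SN1-type bromodehydroxylation of the tertiary alcohol with neighbouring-group participation: the antiperiplanar axial chlorine bridges as the silylated hydroxyl leaves and bromide reopens the chloronium ion at the tertiary carbon trans-diaxially, so that carbon keeps its configuration (net retention, axial tertiary bromide trans to chlorine).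

**Step 7**
Reactants: 13 tert-butyl{[(2R,3R,5R)-5-bromo-2-[(1S,3R,4R)-4-bromo-3-chloro-4-methylcyclohexyl]-2,6,6-trimethyloxan-3-yl]oxy}dimethylsilane
Product: 14 tert-butyl{[(2R,3R,5R)-5-bromo-2-[(1S,3S,4S)-3-bromo-4-chloro-4-methylcyclohexyl]-2,6,6-trimethyloxan-3-yl]oxy}dimethylsilane
Conditions: MeNO2, 75 °C, dark; recovered 13 recycled
Reagents that add atoms: none
Why: Thermal diaxial-to-diequatorial (dyotropic) rearrangement of a vicinal dihalide through a bridged halonium–halide ion pair, as known for steroidal 5α,6β-dihalides: each halogen moves to the neighbouring carbon on its own face (Br to the secondary carbon, Cl to the tertiary carbon), inverting both carbons to the (3S,4S) trans-diequatorial bromochloride; the polar solvent favours the more polar diequatorial isomer.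

**Step 8**
Reactants: 14 tert-butyl{[(2R,3R,5R)-5-bromo-2-[(1S,3S,4S)-3-bromo-4-chloro-4-methylcyclohexyl]-2,6,6-trimethyloxan-3-yl]oxy}dimethylsilane
Product: 15 caespitol, (2R,3R,5R)-5-bromo-2-[(1S,3S,4S)-3-bromo-4-chloro-4-methylcyclohexyl]-2,6,6-trimethyloxan-3-ol
Conditions: HF·pyridine, THF, 0 °C → rt
Reagents that add atoms: none
Why: Fluoride-driven desilylation (Si–F bond formation) under non-basic conditions frees the axial hydroxyl without E2 loss of the tertiary chloride or the secondary bromides; no stereocentre is touched.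

**Compound list**
1 | methyl (2R)-oxirane-2-carboxylate (methyl (R)-glycidate) | COC(=O)[C@H]1CO1 | starting material
2 | (2-methylprop-1-en-1-yl)magnesium bromide | CC(C)=C[Mg]Br | starting material
3 | methyl (2R)-2-hydroxy-5-methylhex-4-enoate | COC(=O)[C@H](O)CC=C(C)C | intermediate
4 | methyl (2R)-2-[(tert-butyldimethylsilyl)oxy]-5-methylhex-4-enoate | COC(=O)[C@H](O[Si](C)(C)C(C)(C)C)CC=C(C)C | intermediate
5 | vinylmagnesium bromide | C=C[Mg]Br | starting material
6 | (2R)-2-[(tert-butyldimethylsilyl)oxy]-N-methoxy-N,5-dimethylhex-4-enamide | CON(C)C(=O)[C@H](O[Si](C)(C)C(C)(C)C)CC=C(C)C | intermediate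
7 | (4R)-4-[(tert-butyldimethylsilyl)oxy]-7-methylocta-1,6-dien-3-one | C=CC(=O)[C@H](O[Si](C)(C)C(C)(C)C)CC=C(C)C | intermediate
8 | isoprene (2-methylbuta-1,3-diene) | C=CC(C)=C | starting material
9 | (3R,5R)-5-bromo-3-[(tert-butyldimethylsilyl)oxy]-2-ethenyl-6,6-dimethyl-3,4,5,6-tetrahydropyrylium triflate | CC1(C)[O+]=C(C=C)[C@H](O[Si](C)(C)C(C)(C)C)C[C@H]1Br.[O-]S(=O)(=O)C(F)(F)F | intermediate
10 | (3R,5R)-5-bromo-3-[(tert-butyldimethylsilyl)oxy]-6,6-dimethyl-2-[(1S)-4-methylcyclohex-3-en-1-yl]-3,4,5,6-tetrahydropyrylium triflate | CC1(C)[O+]=C([C@H]2CCC(C)=CC2)[C@H](O[Si](C)(C)C(C)(C)C)C[C@H]1Br.[O-]S(=O)(=O)C(F)(F)F | intermediate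
11 | tert-butyl{[(2R,3R,5R)-5-bromo-2,6,6-trimethyl-2-[(1S)-4-methylcyclohex-3-en-1-yl]oxan-3-yl]oxy}dimethylsilane | CC1(C)O[C@](C)([C@H]2CCC(C)=CC2)[C@H](O[Si](C)(C)C(C)(C)C)C[C@H]1Br | intermediate
12 | (1R,2R,4S)-4-[(2R,3R,5R)-5-bromo-3-[(tert-butyldimethylsilyl)oxy]-2,6,6-trimethyloxan-2-yl]-2-chloro-1-methylcyclohexan-1-ol | CC1(C)O[C@](C)([C@H]2CC[C@@](C)(O)[C@H](Cl)C2)[C@H](O[Si](C)(C)C(C)(C)C)C[C@H]1Br | intermediate
13 | tert-butyl{[(2R,3R,5R)-5-bromo-2-[(1S,3R,4R)-4-bromo-3-chloro-4-methylcyclohexyl]-2,6,6-trimethyloxan-3-yl]oxy}dimethylsilane (isocaespitol TBS ether) | CC1(C)O[C@](C)([C@H]2CC[C@@](C)(Br)[C@H](Cl)C2)[C@H](O[Si](C)(C)C(C)(C)C)C[C@H]1Br | intermediate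
14 | tert-butyl{[(2R,3R,5R)-5-bromo-2-[(1S,3S,4S)-3-bromo-4-chloro-4-methylcyclohexyl]-2,6,6-trimethyloxan-3-yl]oxy}dimethylsilane (caespitol TBS ether) | CC1(C)O[C@](C)([C@H]2CC[C@](C)(Cl)[C@@H](Br)C2)[C@H](O[Si](C)(C)C(C)(C)C)C[C@H]1Br | intermediate
15 | caespitol, (2R,3R,5R)-5-bromo-2-[(1S,3S,4S)-3-bromo-4-chloro-4-methylcyclohexyl]-2,6,6-trimethyloxan-3-ol | CC1(C)O[C@](C)([C@H]2CC[C@](C)(Cl)[C@@H](Br)C2)[C@H](O)C[C@H]1Br | target

**Step count**
Total steps: 8. Longest linear sequence: 8 steps (1 → 15).

**Three steps most likely to fail**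

Step 4 (cascade). Possible failures are 5-exo attack of the carbonyl oxygen, participation of the silyl ether oxygen, cationic oligomerisation of isoprene, and weak facial control in the cycloaddition. Fallback: starting from 7, the rings are made one at a time. A Me2AlCl-promoted Diels–Alder reaction with 8 gives the ketone (2R)-2-[(tert-butyldimethylsilyl)oxy]-5-methyl-1-[(1S)-4-methylcyclohex-3-en-1-yl]hex-4-en-1-one F1; a chiral oxazaborolidinium catalyst is used if substrate control at the ring carbon is poor. Felkin–Anh addition of MeLi/CeCl3 (methyl anti to the non-chelating silyl ether) gives the tertiary alcohol (2R,3R)-3-[(tert-butyldimethylsilyl)oxy]-6-methyl-2-[(1S)-4-methylcyclohex-3-en-1-yl]hept-5-en-2-ol F2. A 6-endo bromoetherification with 2,4,4,6-tetrabromocyclohexa-2,5-dienone (MeNO2, 0 °C; chair with Br equatorial, methyl axial) closes the oxane and comes back to the route at 11.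

Step 6 (tertiary alcohol to bromide next to C–Cl). Possible failures are E1 elimination and capture of the cation by the oxane oxygen (cineole-type bridging). Fallback: starting from 11, bromine is installed first at the tertiary carbon. Catalyst-controlled epoxidation on the face anti to the oxanyl group (Shi-type fructose-derived ketone, KHSO5) gives the epoxide tert-butyl{[(2R,3R,5R)-5-bromo-2,6,6-trimethyl-2-[(1S,4S,6R)-1-methyl-7-oxabicyclo[4.1.0]heptan-4-yl]oxan-3-yl]oxy}dimethylsilane F3. HBr (or MgBr2·OEt2) opens it at the tertiary carbon trans-diaxially to the bromohydrin (1R,2R,5S)-2-bromo-5-[(2R,3R,5R)-5-bromo-3-[(tert-butyldimethylsilyl)oxy]-2,6,6-trimethyloxan-2-yl]-2-methylcyclohexan-1-ol F4. PPh3/NCS then replaces the axial secondary hydroxyl by chloride through the bromonium ion (neighbouring-group participation, net retention), and the route is rejoined at 13.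

Step 7 (halogen interchange). It is an equilibrium whose position is uncertain, because the product carries an axial methyl group, and HBr loss can compete on heating. Fallback: starting from 13, the silyl group is removed first (HF·pyridine) to give isocaespitol F5, (2R,3R,5R)-5-bromo-2-[(1S,3R,4R)-4-bromo-3-chloro-4-methylcyclohexyl]-2,6,6-trimethyloxan-3-ol. The interchange is then run on the free alcohol as a crystallisation-driven equilibration (hot heptane/nitromethane slurry seeded with product), which arrives directly at 15.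

**Further compounds**
F1 | step 4 | (2R)-2-[(tert-butyldimethylsilyl)oxy]-5-methyl-1-[(1S)-4-methylcyclohex-3-en-1-yl]hex-4-en-1-one | O=C([C@H]1CCC(C)=CC1)[C@H](O[Si](C)(C)C(C)(C)C)CC=C(C)C
F2 | step 4 | (2R,3R)-3-[(tert-butyldimethylsilyl)oxy]-6-methyl-2-[(1S)-4-methylcyclohex-3-en-1-yl]hept-5-en-2-ol | C[C@@](O)([C@H]1CCC(C)=CC1)[C@H](O[Si](C)(C)C(C)(C)C)CC=C(C)C
F3 | step 6 | tert-butyl{[(2R,3R,5R)-5-bromo-2,6,6-trimethyl-2-[(1S,4S,6R)-1-methyl-7-oxabicyclo[4.1.0]heptan-4-yl]oxan-3-yl]oxy}dimethylsilane | CC1(C)O[C@](C)([C@H]2CC[C@]3(C)O[C@@H]3C2)[C@H](O[Si](C)(C)C(C)(C)C)C[C@H]1Br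
F4 | step 6 | (1R,2R,5S)-2-bromo-5-[(2R,3R,5R)-5-bromo-3-[(tert-butyldimethylsilyl)oxy]-2,6,6-trimethyloxan-2-yl]-2-methylcyclohexan-1-ol | CC1(C)O[C@](C)([C@H]2CC[C@@](C)(Br)[C@H](O)C2)[C@H](O[Si](C)(C)C(C)(C)C)C[C@H]1Br
F5 | step 7 | isocaespitol, (2R,3R,5R)-5-bromo-2-[(1S,3R,4R)-4-bromo-3-chloro-4-methylcyclohexyl]-2,6,6-trimethyloxan-3-ol | CC1(C)O[C@](C)([C@H]2CC[C@@](C)(Br)[C@H](Cl)C2)[C@H](O)C[C@H]1Br
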